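Start from a small charge: each flask holds free catalyst in millimolar amounts against 4.5 mM of impurity.

in all of them: impurity 4.5 mM
- alder: left-handed substrate 1 M; right-handed substrate 1 M; partner 1 equiv; free catalyst 0.57 mol%; run made earlier
- birch: left-handed substrate 1 M; right-handed substrate 1 M; partner 1 equiv; free catalyst 1.3 mol%; run made earlier
- flask: left-handed substrate 1.0 M; right-handed substrate 1.0 M; partner 1.00 equiv; free catalyst 0.85 mol%; time 10 d

| run | time / d | left-handed substrate / % | right-handed substrate / % |
|---|---|---|---|
| alder | 0.500 | 40.0 | 45.8 |
| alder | 0.833 | 38.0 | 42.9 |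
| alder | 1.04 | 35.5 | 43.8 |
| alder | 1.67 | 34.7 | 40.5 |
| alder | 2.50 | 29.8 | 39.5 |
| alder | 4.00 | 26.4 | 38.2 |
| alder | 6.00 | 23.3 | 35.8 |
| birch | 0.500 | 28.4 | 38.9 |
| birch | 0.833 | 25.2 | 37.1 |
| birch | 1.04 | 23.9 | 37.5 |
| birch | 1.67 | 19.7 | 34.9 |
| birch | 2.50 | 19.3 | 34.4 |
| birch | 4.00 | 18.9 | 32.8 |
| birch | 6.00 | 16.7 | 32.0 |

(each reading ± 1 percentage point)

- free catalyst is single-handed; left-handed substrate and right-handed substrate are mirror images of each other, charged as a racemate, each of them at the stated concentration
- an excess is the difference of the two amounts in percent of their sum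
- an excess is below zero if the other one leads

- part of the left-handed substrate and right-handed substrate charged together that has reacted at 10 d
- excess of left-handed product over right-handed product in the product at 10 d
- excess of right-handed substrate over left-handed substrate among what is left of the two at 10 d

Solve two extreme flasks. In the first, the impurity does nothing, so time scales with the catalyst charged. In the second, the impurity binds free catalyst one to one and fast, as limiting reagent of that titration. Take that step as settled and count what it leaves free:

alder: [free catalyst] = 5.70 mM − 4.5 mM = 1.20 mM

birch: [free catalyst] = 13.0 mM − 4.5 mM = 8.50 mM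

flask: [free catalyst] = 8.50 mM − 4.5 mM = 4.00 mM

Call the last figure of each line the working catalyst: the catalyst charged less the impurity charged.

Now test the extremes. Birch should run faster than alder by 2.28 in the first and 7.08 in the second. Read the runs: alder at 6.00 d stands about where birch stands at 1.04 d, a stretch of 5.77. That lies between the extremes, nearer the titrated one.

Map the flask onto birch:

no titration: 10 d × 8.50 mM / 13.0 mM = 6.54 d

titration: 10 d × 4.00 mM / 8.50 mM = 4.71 d

Birch has reacted 48.3 % at 4.00 d and 51.3 % at 6.00 d. So I commit to a c in that span, nearer its low end.

The forecast gives c 49.4 % (45.5 % to 53 %), eP 29.6 % (26 % to 33 %) and eS 28.9 % (24 % to 33 %), on “the impurity stoichiometrically killing catalyst”.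

The flask gives c 49.0 %, eP 30.0 % and eS 28.8 %.

    partner + free catalyst + left-handed substrate → free catalyst + left-handed product (k = 0.196 /M²/min)
    2 free catalyst → spent catalyst B (k = 0.0278 /M/min)
    partner + free catalyst + right-handed substrate → free catalyst + right-handed product (k = 0.0813 /M²/min)
    free catalyst + impurity → spent catalyst A (k = 3.33 /M/min)

The working catalyst predicts spent catalyst A at 52.9 % of the catalyst charged, and the flask holds 52.9 % at 10.0 d. The neighbour with 1.70 equiv of partner has the same charges of free catalyst and impurity, so the same working catalyst, and holds 52.9 % at 10.0 d. With partner down to 2.03 % of its charge, the flask's product excess stands at 30.0 %, against 6.31 % in the run with partner held at its charge. The neighbour, with more partner charged, ends at 18.2 %.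

(The earlier runs and the new flask come from a simulation on assumed constants.)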